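**Retrosynthetic overview**
1. 18 ⇒ spiro-dithioketal 17. C4=O is unmasked last, so the base-labile flavanone exists only in the final, near-neutral step.
2. 17 ⇒ phenol-carbinol 16. The O1–C2 bond forms by intramolecular Mitsunobu reaction with inversion (R → S). This closes ring C, the only ring of the target that is built; rings A and B are bought.
3. 16 ⇒ aryl-dithiane 13 + (S)-styrene oxide 3. The C3–C4 bond forms by dithiane umpolung and epoxide opening.
4. 3 ⇒ 2-chloroacetophenone 1. A ketoreductase sets the sole stereocentre, followed by halohydrin closure.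
5. 13 ⇒ 3,5-dimethoxyphenol 4, by reverse-prenyl ether/aromatic Claisen (ring symmetry gives one regioisomer) and Mg-directed ortho-formylation. Ring order: oxirane (temporary) → dithiane (temporary) → ring C.

Assumption: the given SMILES is read as (2S), and commercial ketoreductase preparations and NADP+ count as catalysts.

**Step 1**
Reactants: 1 2-chloro-1-phenylethan-1-one
Product: 2 (S)-2-chloro-1-phenylethan-1-ol
Conditions: ketoreductase (NADPH-dependent anti-Prelog alcohol dehydrogenase, Lactobacillus kefir/brevis type), NADP+ (cat.), i-PrOH (15% v/v), K-phosphate buffer pH 7.0, 1 mM MgCl2, 30 °C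
Reagents that add atoms: none
Why: Biocatalytic asymmetric ketone reduction, in which the ketoreductase delivers hydride from NADPH (recycled by i-PrOH) to one face of the prochiral α-chloroketone in the anti-Prelog sense, setting the only stereocentre as (S) in >99% ee on a routine substrate class for these enzymes.

**Step 2**
Reactants: 2 (S)-2-chloro-1-phenylethan-1-ol
Product: 3 (S)-2-phenyloxirane
Conditions: 2 M aq NaOH, MTBE, 0 °C to rt
Reagents that add atoms: none
Why: Intramolecular Williamson (halohydrin) closure, in which the alkoxide displaces the primary chloride and the C–O bond at the stereocentre is never broken, so (S) is retained.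

**Step 3**
Reactants: 4 3,5-dimethoxyphenol; 5 3-chloro-3-methylbut-1-yne
Product: 6 1,3-dimethoxy-5-[(2-methylbut-3-yn-2-yl)oxy]benzene
Conditions: DBU (1.3 equiv), CuCl2·2H2O (0.5 mol %), MeCN, 0 °C
Reagents that add atoms: none
Why: Copper-catalysed O-propargylation of a phenol with a tertiary propargylic chloride gives the aryl 1,1-dimethylpropargyl ether at 0 °C, well below the temperature at which it would rearrange to a chromene.

**Step 4**
Reactants: 6 1,3-dimethoxy-5-[(2-methylbut-3-yn-2-yl)oxy]benzene
Product: 7 1,3-dimethoxy-5-[(2-methylbut-3-en-2-yl)oxy]benzene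
Conditions: H2 (1 atm), Lindlar catalyst, quinoline, EtOAc, rt; filter through Celite, use crude
Reagents that add atoms: none
Why: Lindlar semi-hydrogenation stops the terminal alkyne at the alkene and leaves the arene and the tertiary ether untouched.

**Step 5**
Reactants: 7 1,3-dimethoxy-5-[(2-methylbut-3-en-2-yl)oxy]benzene
Product: 9 3,5-dimethoxy-2-(3-methylbut-2-en-1-yl)phenol, via ortho-dienone 8 (not isolated)
Conditions: PhNEt2, 130 °C, 2 h, Ar
Reagents that add atoms: none
Why: In this aromatic Claisen [3,3] rearrangement the two ortho positions are equivalent by symmetry, allyl inversion turns the 1,1-dimethylallyl group into prenyl, the dienone tautomerises to the phenol, and the basic solvent suppresses acid-catalysed chroman formation.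

**Step 6**
Reactants: 9 3,5-dimethoxy-2-(3-methylbut-2-en-1-yl)phenol
Product: 11 2-hydroxy-4,6-dimethoxy-3-(3-methylbut-2-en-1-yl)benzaldehyde, via salicyl alcohol 10 (not isolated)
Conditions: anhydrous MgCl2 (2 equiv), Et3N (4 equiv), (CH2O)n (6 equiv), THF, reflux; cold 1 M HCl work-up
Reagents that add atoms: paraformaldehyde (reacts as formaldehyde), C=O
Why: In the Casnati–Skattebøl ortho-formylation, Mg(II) chelation delivers formaldehyde only to the single free ortho carbon (the para position stays untouched), and a second formaldehyde oxidises the salicyl alcohol by Oppenauer-type hydride transfer, with the prenyl group inert.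

**Step 7**
Reactants: 11 2-hydroxy-4,6-dimethoxy-3-(3-methylbut-2-en-1-yl)benzaldehyde
Product: 12 4,6-dimethoxy-3-(3-methylbut-2-en-1-yl)-2-[(triisopropylsilyl)oxy]benzaldehyde
Conditions: TIPSOTf (1.3 equiv), 2,6-lutidine (2 equiv), CH2Cl2, 0 °C to rt
Reagents that add atoms: triisopropylsilyl triflate, CC(C)[Si](OS(=O)(=O)C(F)(F)F)(C(C)C)C(C)C
Why: Silyl ether formation with the reactive triflate overcomes the chelated, flanked phenol; the TIPS group blocks acid-induced chroman closure, tolerates BF3 and n-BuLi, and is too bulky to migrate easily.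

**Step 8**
Reactants: 12 4,6-dimethoxy-3-(3-methylbut-2-en-1-yl)-2-[(triisopropylsilyl)oxy]benzaldehyde
Product: 13 2-{4,6-dimethoxy-3-(3-methylbut-2-en-1-yl)-2-[(triisopropylsilyl)oxy]phenyl}-1,3-dithiane
Conditions: HS(CH2)3SH (1.2 equiv), BF3·OEt2 (20 mol %), 4 Å MS, CH2Cl2, −20 to 0 °C
Reagents that add atoms: propane-1,3-dithiol, SCCCS
Why: Lewis-acid-catalysed dithioacetalisation works because the electron-rich aldehyde ionises readily, so catalytic BF3 at low temperature suffices and spares the trisubstituted alkene and the aryl silyl ether.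

**Step 9**
Reactants: 13 2-{4,6-dimethoxy-3-(3-methylbut-2-en-1-yl)-2-[(triisopropylsilyl)oxy]phenyl}-1,3-dithiane; 3 (S)-2-phenyloxirane
Product: 15 (R)-2-(2-{4,6-dimethoxy-3-(3-methylbut-2-en-1-yl)-2-[(triisopropylsilyl)oxy]phenyl}-1,3-dithian-2-yl)-1-phenylethan-1-ol, via 2-lithiodithiane 14 (not isolated)
Conditions: n-BuLi (1.05 equiv), THF (no HMPA), −78 to −30 °C, 1 h; then 3 (1.3 equiv), −78 to 0 °C, 12 h; sat. aq NH4Cl
Reagents that add atoms: none
Why: In this Corey–Seebach umpolung the bulky dithiane anion opens the epoxide by SN2 at the unsubstituted carbon, so the stereocentre is not touched and its descriptor changes from S to R only because the CIP ranking of CH2 and Ph is exchanged.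

**Step 10**
Reactants: 15 (R)-2-(2-{4,6-dimethoxy-3-(3-methylbut-2-en-1-yl)-2-[(triisopropylsilyl)oxy]phenyl}-1,3-dithian-2-yl)-1-phenylethan-1-ol
Product: 16 2-{2-[(R)-2-hydroxy-2-phenylethyl]-1,3-dithian-2-yl}-3,5-dimethoxy-6-(3-methylbut-2-en-1-yl)phenol
Conditions: TBAF (1.1 equiv), AcOH (1.1 equiv), THF, 0 °C
Reagents that add atoms: none
Why: Buffered fluoride desilylation cleaves the aryl Si–O bond selectively and leaves the dithiane, prenyl group and carbinol stereocentre untouched.

**Step 11**
Reactants: 16 2-{2-[(R)-2-hydroxy-2-phenylethyl]-1,3-dithian-2-yl}-3,5-dimethoxy-6-(3-methylbut-2-en-1-yl)phenol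
Product: 17 (S)-5,7-dimethoxy-8-(3-methylbut-2-en-1-yl)-2-phenylspiro[chromane-4,2'-[1,3]dithiane]
Conditions: PPh3 (1.5 equiv), DIAD (1.5 equiv), THF (0.02 M), 0 °C to rt
Reagents that add atoms: none
Why: In this intramolecular Mitsunobu etherification the phenol displaces the activated benzylic oxygen in a 6-exo-tet SN2 with clean inversion (R → S), and the dithiane removes the C3 acidity that would otherwise allow E1cB loss to a chalcone.

**Step 12**
Reactants: 17 (S)-5,7-dimethoxy-8-(3-methylbut-2-en-1-yl)-2-phenylspiro[chromane-4,2'-[1,3]dithiane]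
Product: 18 (2S)-5,7-dimethoxy-8-(3-methylbut-2-en-1-yl)-2-phenylchroman-4-one (candidone)
Conditions: MeI (15 equiv), CaCO3 (5 equiv), MeCN/H2O 9:1, 40 °C, dark
Reagents that add atoms: water, O
Why: In this alkylative dithiane hydrolysis, S-methylation gives an aryl-stabilised thionium ion that water captures, MeI does not touch the prenyl alkene or the arene, and the CaCO3 buffer keeps the medium too mild for enolisation or retro-oxa-Michael racemisation at C2.

**Compound list**
1 | 2-chloro-1-phenylethan-1-one | O=C(CCl)c1ccccc1 | starting material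
2 | (S)-2-chloro-1-phenylethan-1-ol | O[C@H](CCl)c1ccccc1 | intermediate
3 | (S)-2-phenyloxirane | C1O[C@H]1c2ccccc2 | intermediate
4 | 3,5-dimethoxyphenol | COc1cc(O)cc(OC)c1 | starting material
5 | 3-chloro-3-methylbut-1-yne | C#CC(C)(C)Cl | starting material
6 | 1,3-dimethoxy-5-[(2-methylbut-3-yn-2-yl)oxy]benzene | COc1cc(OC)cc(OC(C)(C)C#C)c1 | intermediate
7 | 1,3-dimethoxy-5-[(2-methylbut-3-en-2-yl)oxy]benzene | COc1cc(OC)cc(OC(C)(C)C=C)c1 | intermediate
8 | 3,5-dimethoxy-6-(3-methylbut-2-en-1-yl)cyclohexa-2,4-dien-1-one (racemic, transient, not isolated) | O=C1C=C(OC)C=C(OC)C1CC=C(C)C | intermediate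
9 | 3,5-dimethoxy-2-(3-methylbut-2-en-1-yl)phenol | COc1cc(O)c(CC=C(C)C)c(OC)c1 | intermediate
10 | 2-(hydroxymethyl)-3,5-dimethoxy-6-(3-methylbut-2-en-1-yl)phenol (present as its magnesium salt, not isolated) | COc1cc(OC)c(CO)c(O)c1CC=C(C)C | intermediate
11 | 2-hydroxy-4,6-dimethoxy-3-(3-methylbut-2-en-1-yl)benzaldehyde | COc1cc(OC)c(C=O)c(O)c1CC=C(C)C | intermediate
12 | 4,6-dimethoxy-3-(3-methylbut-2-en-1-yl)-2-[(triisopropylsilyl)oxy]benzaldehyde | COc1cc(OC)c(C=O)c(O[Si](C(C)C)(C(C)C)C(C)C)c1CC=C(C)C | intermediate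
13 | 2-{4,6-dimethoxy-3-(3-methylbut-2-en-1-yl)-2-[(triisopropylsilyl)oxy]phenyl}-1,3-dithiane | COc1cc(OC)c(C2SCCCS2)c(O[Si](C(C)C)(C(C)C)C(C)C)c1CC=C(C)C | intermediate
14 | 2-lithio derivative of 13 (not isolated) | COc1cc(OC)c(C2([Li])SCCCS2)c(O[Si](C(C)C)(C(C)C)C(C)C)c1CC=C(C)C | intermediate
15 | (R)-2-(2-{4,6-dimethoxy-3-(3-methylbut-2-en-1-yl)-2-[(triisopropylsilyl)oxy]phenyl}-1,3-dithian-2-yl)-1-phenylethan-1-ol | COc1cc(OC)c(C2(C[C@@H](O)c3ccccc3)SCCCS2)c(O[Si](C(C)C)(C(C)C)C(C)C)c1CC=C(C)C | intermediate
16 | 2-{2-[(R)-2-hydroxy-2-phenylethyl]-1,3-dithian-2-yl}-3,5-dimethoxy-6-(3-methylbut-2-en-1-yl)phenol | COc1cc(OC)c(C2(C[C@@H](O)c3ccccc3)SCCCS2)c(O)c1CC=C(C)C | intermediate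
17 | (S)-5,7-dimethoxy-8-(3-methylbut-2-en-1-yl)-2-phenylspiro[chromane-4,2'-[1,3]dithiane] | COc1cc(OC)c2c(c1CC=C(C)C)O[C@H](c1ccccc1)CC23SCCCS3 | intermediate
18 | (2S)-5,7-dimethoxy-8-(3-methylbut-2-en-1-yl)-2-phenylchroman-4-one (candidone) | COc1cc(OC)c2c(c1CC=C(C)C)O[C@H](c1ccccc1)CC2=O | target

**Totals**
Total step count: 12.
Longest linear sequence: 10 steps (steps 3–12, from 4). Steps 1–2 form the convergent branch.

**Three steps most likely to fail**

Step 9 (dithiane lithiation and epoxide opening).
- Risks: the di-ortho-substituted, electron-rich aryl dithiane may deprotonate slowly. Its anion may be too hindered for the epoxide. It may also suffer O→C silyl migration.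
- Fallback: it sets out from 13, with 2 as the chiral partner, and comes back at 17. It reverses the order of bond formation. Buffered TBAF frees 2-(1,3-dithian-2-yl)-3,5-dimethoxy-6-(3-methylbut-2-en-1-yl)phenol F1. An intermolecular Mitsunobu etherification of F1 with chlorohydrin 2 (PPh3, DIAD, concentrated toluene) gives, with inversion, (R)-2-[2-(2-chloro-1-phenylethoxy)-4,6-dimethoxy-3-(3-methylbut-2-en-1-yl)phenyl]-1,3-dithiane F2. n-BuLi at −78 °C then forms the 2-lithio derivative F3. F3 carries no silyl group and closes the C3–C4 bond by intramolecular 6-exo-tet alkylation of the primary chloride, giving 17 directly.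

Step 11 (Mitsunobu ring closure).
- Risks: the flanked phenol may engage poorly, leading to hydrazide capture or elimination. Any ionisation of the benzylic oxyphosphonium would erode the ee.
- Fallback: it sets out from 15 and comes back at 17. It replaces redox condensation with a fluoride-triggered phenoxide SN2. The carbinol of 15 is mesylated while the phenol is still silylated (MsCl, Et3N, CH2Cl2, −40 °C, used crude), giving the (R)-methanesulfonate F4. TBAF in THF at −20 °C then releases the phenoxide of the desilylated mesylate F5. As a naked ammonium phenoxide, F5 displaces the mesylate with inversion in the same flask to give 17.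

Step 12 (unmasking of C4=O).
- Risks: the hindered spiro-dithioketal peri to the 5-OMe group may hydrolyse sluggishly. Long heating could then start to racemise the flavanone.
- Fallback: it sets out from 16 and comes back at 18. It unmasks the ketone in the open-chain series, where the stereocentre is a simple carbinol. MeI/CaCO3 in aqueous MeCN converts 16 into (R)-3-hydroxy-1-[2-hydroxy-4,6-dimethoxy-3-(3-methylbut-2-en-1-yl)phenyl]-3-phenylpropan-1-one F6. F6 is then cyclised with inversion by an intramolecular Mitsunobu reaction (PPh3, DIAD, toluene, 0 °C) to 18. Any chalcone formed by dehydration is separable and does not cyclise under these neutral conditions, so it cannot dilute the ee.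

**Further compounds**
F1 | step 9 | 2-(1,3-dithian-2-yl)-3,5-dimethoxy-6-(3-methylbut-2-en-1-yl)phenol | COc1cc(OC)c(C2SCCCS2)c(O)c1CC=C(C)C
F2 | step 9 | (R)-2-[2-(2-chloro-1-phenylethoxy)-4,6-dimethoxy-3-(3-methylbut-2-en-1-yl)phenyl]-1,3-dithiane | COc1cc(OC)c(C2SCCCS2)c(O[C@@H](CCl)c2ccccc2)c1CC=C(C)C
F3 | step 9 | 2-lithio derivative of F2 | COc1cc(OC)c(C2([Li])SCCCS2)c(O[C@@H](CCl)c2ccccc2)c1CC=C(C)C
F4 | step 11 | (R)-methanesulfonate of 15 | COc1cc(OC)c(C2(C[C@@H](OS(C)(=O)=O)c3ccccc3)SCCCS2)c(O[Si](C(C)C)(C(C)C)C(C)C)c1CC=C(C)C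
F5 | step 11 | desilylated mesylate (reacts as its phenoxide) | COc1cc(OC)c(C2(C[C@@H](OS(C)(=O)=O)c3ccccc3)SCCCS2)c(O)c1CC=C(C)C
F6 | step 12 | (R)-3-hydroxy-1-[2-hydroxy-4,6-dimethoxy-3-(3-methylbut-2-en-1-yl)phenyl]-3-phenylpropan-1-one | COc1cc(OC)c(C(=O)C[C@@H](O)c2ccccc2)c(O)c1CC=C(C)C
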